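**Plan**

1. Cuts (labdane numbering): C13=C14 and C13–C16 go first, which folds the side chain onto the C8 oxygen as a temporary δ-lactone (ring C, compound 20). Then, as one retrosynthetic event, C8–O and C9–C10 are cut and C4 is moved from C5 back to C10. This shrinks ring A (C1–C5, C10) to a cyclopentane (C1–C4, C10) with C5 outside the ring as a carbinyl mesylate (16). Last, C6–C7 and C5–C6 are cut.
2. Enabling feature: in ring A the methine C5 lies between the two fully substituted carbons C4 (gem-dimethyl) and C10 (C20 methyl), next to C3–Br. Without C5 these atoms are the 3-substituted 1,2,2-trimethylcyclopentane of camphanic acid. A cation at exocyclic C5 draws over C4, the best migrating group on C10, and leaves exactly the C10 cation of a labdane cyclisation.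
3. Forward order: the five-membered precursor of ring A comes from the chiral pool, then Br goes on C3, C6 is added with MeLi, and C7–C13 by enolate allylation. The key step enlarges ring A and closes ring B and temporary ring C in one operation from a monocyclic precursor. MeLi then opens ring C, and olefination and reduction finish the chain.
4. Stereochemistry: C3 comes from camphanic acid by one SN2 inversion, and the C5 carbinol from a CBS reduction. In the key step C5 and C10 are set by two inversions along the antiperiplanar O–C5/C10–C4 array, and C9 and C8 by chair anti addition to the E alkene (E from the SeO2 oxidation). C13=C14 (E) comes from the HWE reaction.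

Key step: step 10

Remark: labdane numbering is used for all intermediates (C1–C10 decalin carbons, C11–C16 side chain, C17 on C8, C18/C19 on C4, C20 on C10). Compounds 1, 2 and 7 and solutions of LiN(i-Pr)2 and MeLi are taken as commercial.

**Step 1**
Reactants: 1 tert-butyl acetate; 2 prenyl bromide (1-bromo-3-methylbut-2-ene)
Product: 4 tert-butyl 5-methylhex-4-enoate, via lithium enolate 3 (not isolated)
Conditions: LiN(i-Pr)2, THF, −78 °C; then 2, −78 °C to rt
Reagents that add atoms: lithium diisopropylamide, CC(C)N([Li])C(C)C (its lithium stays in 3 only)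
Why: Alkylation of an ester lithium enolate (SN2 at the primary allylic bromide) joins C11 to C12, and no stereocentre is formed.

**Step 2**
Reactants: 4 tert-butyl 5-methylhex-4-enoate
Product: 5 tert-butyl (4E)-6-hydroxy-5-methylhex-4-enoate
Conditions: SeO2 (cat.), t-BuOOH, CH2Cl2, 0 °C to rt
Reagents that add atoms: tert-butyl hydroperoxide, CC(C)(C)OO
Why: Riley allylic oxidation (ene reaction, then [2,3]-sigmatropic shift) hydroxylates only the methyl group trans to the chain of a trisubstituted alkene, which fixes the E geometry of the later C8=C9 bond.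

**Step 3**
Reactants: 5 tert-butyl (4E)-6-hydroxy-5-methylhex-4-enoate
Product: 6 tert-butyl (4E)-6-bromo-5-methylhex-4-enoate
Conditions: CBr4, PPh3, CH2Cl2, 0 °C
Reagents that add atoms: carbon tetrabromide, BrC(Br)(Br)Br
Why: The Appel reaction at a primary allylic alcohol runs by SN2 under neutral conditions, so the E alkene and the tert-butyl ester should stay untouched.

**Step 4**
Reactants: 7 (1S,4R)-4,7,7-trimethyl-3-oxo-2-oxabicyclo[2.2.1]heptane-1-carbonyl chloride ((−)-camphanic chloride)
Product: 9 (1S,4R)-4,7,7-trimethyl-2-oxabicyclo[2.2.1]heptan-3-one, via Barton ester 8 (not isolated)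
Conditions: sodium 1-oxidopyridine-2-thione (NaC5H4NOS), 4-(dimethylamino)pyridine (cat.), toluene, rt, dark; then t-BuSH, hν (tungsten lamp), 80 °C
Reagents that add atoms: sodium 1-oxidopyridine-2-thione, [Na+].[O-]N1C=CC=CC1=S (its atoms stay in 8 only)
Why: Barton reductive decarboxylation: ester 8 fragments in a radical chain to CO2 and the bridgehead radical, which takes hydrogen from the thiol, and the bicycle allows only retention, so C3 keeps its oxygen on the face of the C10 carbonyl.

**Step 5**
Reactants: 9 (1S,4R)-4,7,7-trimethyl-2-oxabicyclo[2.2.1]heptan-3-one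
Product: 11 1-[(1R,3S)-3-hydroxy-1,2,2-trimethylcyclopentyl]ethan-1-one (OH cis to acetyl), via lithium hemiketal alkoxide 10 (not isolated)
Conditions: MeLi (1.05 equiv), Et2O, −78 °C; then AcOH in Et2O, −78 °C
Reagents that add atoms: methyllithium, [Li]C
Why: Single addition of an organolithium to a lactone: alkoxide 10 should hold at −78 °C because its sp3 carbon eases the angle strain of the bridged carbonyl and the flanking quaternary C10 slows a second attack, and the cold acid quench releases the cis-hydroxy ketone with C3 and C10 unchanged.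

**Step 6**
Reactants: 11 1-[(1R,3S)-3-hydroxy-1,2,2-trimethylcyclopentyl]ethan-1-one
Product: 12 1-[(1R,3R)-3-bromo-1,2,2-trimethylcyclopentyl]ethan-1-one (Br trans to acetyl)
Conditions: CBr4, P(n-C8H17)3, toluene, 70 °C
Reagents that add atoms: carbon tetrabromide, BrC(Br)(Br)Br
Why: Appel reaction with inversion: bromide attacks the phosphonium-activated C3 from the rear, on the face of the C20 methyl, so the (3S)-carbinol becomes the (3R)-bromide of the target; SN2 next to a quaternary carbon is known for 2,2-dimethylcycloalkanols under such conditions, a cyclopentane being the best case, and the acetyl group is cis to the leaving group and cannot take part.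

**Step 7**
Reactants: 12 1-[(1R,3R)-3-bromo-1,2,2-trimethylcyclopentyl]ethan-1-one; 6 tert-butyl (4E)-6-bromo-5-methylhex-4-enoate
Product: 14 tert-butyl (4E)-8-[(1R,3R)-3-bromo-1,2,2-trimethylcyclopentyl]-5-methyl-8-oxooct-4-enoate, via lithium enolate 13 (not isolated)
Conditions: LiN(i-Pr)2, THF, −78 °C; then 6, DMPU, −78 to −30 °C
Reagents that add atoms: lithium diisopropylamide, CC(C)N([Li])C(C)C (its lithium stays in 13 only)
Why: Kinetic lithium enolate alkylation: 12 can enolise only toward its methyl group (C6), the allylic bromide is far more reactive than the neopentylic C3 bromide, whose internal displacement would be a disfavoured 5-(enolendo)-exo-tet closure, and no stereocentre is touched.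

**Step 8**
Reactants: 14 tert-butyl (4E)-8-[(1R,3R)-3-bromo-1,2,2-trimethylcyclopentyl]-5-methyl-8-oxooct-4-enoate
Product: 15 tert-butyl (4E,8R)-8-[(1R,3R)-3-bromo-1,2,2-trimethylcyclopentyl]-8-hydroxy-5-methyloct-4-enoate
Conditions: (S)-1-methyl-3,3-diphenyltetrahydro-1H,3H-pyrrolo[1,2-c][1,3,2]oxazaborole ((S)-Me-CBS, 0.3 equiv), catecholborane, toluene, −40 to −20 °C; then MeOH, aq. NaHCO3
Reagents that add atoms: none
Why: Corey–Bakshi–Shibata reduction: the catalyst tells the tertiary-alkyl side (C10) from the primary-alkyl side (C6) of the ketone, as with pinacolone-type ketones, so the (S)-catalyst should give the (8R)-carbinol (C5), while catecholborane leaves alkene, ester and bromide alone.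

**Step 9**
Reactants: 15 tert-butyl (4E,8R)-8-[(1R,3R)-3-bromo-1,2,2-trimethylcyclopentyl]-8-hydroxy-5-methyloct-4-enoate
Product: 16 tert-butyl (4E,8R)-8-[(1R,3R)-3-bromo-1,2,2-trimethylcyclopentyl]-5-methyl-8-(methylsulfonyloxy)oct-4-enoate
Conditions: MsCl, Et3N, CH2Cl2, −10 °C
Reagents that add atoms: methanesulfonyl chloride, CS(=O)(=O)Cl
Why: Mesylation by way of sulfene works on hindered secondary alcohols, keeps the C5 configuration because the C–O bond is not broken, and installs the activating group for the key step.

**Step 10**
Reactants: 16 tert-butyl (4E,8R)-8-[(1R,3R)-3-bromo-1,2,2-trimethylcyclopentyl]-5-methyl-8-(methylsulfonyloxy)oct-4-enoate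
Product: 20 (3R,5S,8S,9S,10R)-3-bromo-14,15,16-trinorlabdan-13,8-olide, via cyclohexyl cation 17 (not isolated), via decalyl cation 18 (not isolated), via lactonium ion 19 (not isolated)
Conditions: (CF3)2CHOH, 2,6-lutidine (2.5 equiv), 45 °C
Reagents that add atoms: none
Why: Proposed new method: in the strongly ionising, barely nucleophilic solvent the neopentylic C5–OMs bond ionises with help from the antiperiplanar C10–C4 bond, so that C4 shifts from C10 to C5 (Wagner–Meerwein 1,2-shift) and the cyclopentane C10–C1–C2–C3–C4 takes up C5 to become six-membered ring A with a tertiary cation at C10 (17), which the C8=C9 alkene attacks to give the C8 cation 18, trapped by the ester carbonyl oxygen as 19, which sheds isobutene. The closest known reaction types are the solvolytic cyclopentylcarbinyl-to-cyclohexyl ring expansion of sulfonates and the cation–olefin bicyclisation of homofarnesic-type acids and esters to lactones; their union has its model in the ring-expansion/ring-closure relay of triterpene cyclases (oxidosqualene cyclase class) but has not been run on such a substrate. Ring B closes 6-endo-trig at the alkene through a chair, and temporary ring C closes as a six-membered lactone by attack of the carbonyl oxygen on C8. C5 is set by inversion at the (8R)-carbinol carbon, C10 by attack of C9 on the lobe opposite to the departing C4 (inversion of the camphanic quaternary centre, hence H5 and C20 trans), C9 and C8 by anti addition of C10 and O across the E alkene in the chair (C11 and O equatorial, C17 axial), while C3 is a spectator whose bromine ends up equatorial. The step needs migration of C4 rather than C1 or C20 and initiation at C5 only: C4 is the only tertiary alkyl group on C10 and its shift relieves the strain of the two adjacent quaternary carbons, the bromine stands trans to the C5 arm and cannot bridge to it, and the lutidine buffer keeps the alkene from being protonated.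

**Step 11**
Reactants: 20 (3R,5S,8S,9S,10R)-3-bromo-14,15,16-trinorlabdan-13,8-olide
Product: 22 (3R,5S,8S,9S,10R)-3-bromo-8-hydroxy-14,15-dinorlabdan-13-one, via lithium hemiketal alkoxide 21 (not isolated)
Conditions: MeLi (1.1 equiv), THF, −78 °C; then AcOH in THF, −78 °C
Reagents that add atoms: methyllithium, [Li]C
Why: Single addition of MeLi to a lactone, known for terpenoid lactones of the sclareolide type: alkoxide 21 holds at −78 °C and opens on work-up to the C13 methyl ketone and the free C8 tertiary alcohol, which removes temporary ring C without touching the equatorial neopentylic bromide.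

**Step 12**
Reactants: 22 (3R,5S,8S,9S,10R)-3-bromo-8-hydroxy-14,15-dinorlabdan-13-one
Product: 23 ethyl (3R,5S,8S,9S,10R,13E)-3-bromo-8-hydroxylabd-13-en-15-oate
Conditions: (EtO)2P(O)CH2CO2Et, NaH, THF, 0 to 45 °C
Reagents that add atoms: triethyl phosphonoacetate, CCOC(=O)CP(=O)(OCC)OCC
Why: Horner–Wadsworth–Emmons olefination of a methyl ketone favours the E enoate (ester trans to the larger C12 chain), the minor Z isomer being removable by chromatography, and the equatorial C3 bromide has no antiperiplanar hydrogen and should resist elimination.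

**Step 13**
Reactants: 23 ethyl (3R,5S,8S,9S,10R,13E)-3-bromo-8-hydroxylabd-13-en-15-oate
Product: 24 (3R,5S,8S,9S,10R,13E)-3-bromolabd-13-ene-8,15-diol (target)
Conditions: i-Bu2AlH (3.5 equiv), CH2Cl2, −78 °C; then aq. potassium sodium tartrate
Reagents that add atoms: none
Why: 1,2-Reduction of the α,β-unsaturated ester by i-Bu2AlH gives the allylic alcohol with the alkene geometry kept, and the alkyl bromide and tertiary alcohol are inert at −78 °C.

**Compound list**

1 | tert-butyl acetate | CC(=O)OC(C)(C)C | starting material
2 | prenyl bromide (1-bromo-3-methylbut-2-ene) | CC(C)=CCBr | starting material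
3 | lithium enolate of tert-butyl acetate (not isolated) | C=C(O[Li])OC(C)(C)C | intermediate
4 | tert-butyl 5-methylhex-4-enoate | CC(C)=CCCC(=O)OC(C)(C)C | intermediate
5 | tert-butyl (4E)-6-hydroxy-5-methylhex-4-enoate | OC/C(C)=C/CCC(=O)OC(C)(C)C | intermediate
6 | tert-butyl (4E)-6-bromo-5-methylhex-4-enoate | BrC/C(C)=C/CCC(=O)OC(C)(C)C | intermediate
7 | (1S,4R)-(−)-camphanic chloride | ClC(=O)[C@@]12CC[C@@](C)(C(=O)O1)C2(C)C | starting material
8 | 2-thioxopyridin-1(2H)-yl (1S,4R)-camphanate, Barton ester (not isolated) | O=C(ON3C=CC=CC3=S)[C@@]12CC[C@@](C)(C(=O)O1)C2(C)C | intermediate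
9 | (1S,4R)-4,7,7-trimethyl-2-oxabicyclo[2.2.1]heptan-3-one | O=C1O[C@H]2CC[C@]1(C)C2(C)C | intermediate
10 | lithium alkoxide of the bicyclic methyl hemiketal of 9 (not isolated) | [Li]OC1(C)O[C@H]2CC[C@]1(C)C2(C)C | intermediate
11 | 1-[(1R,3S)-3-hydroxy-1,2,2-trimethylcyclopentyl]ethan-1-one | CC(=O)[C@]1(C)CC[C@H](O)C1(C)C | intermediate
12 | 1-[(1R,3R)-3-bromo-1,2,2-trimethylcyclopentyl]ethan-1-one | CC(=O)[C@]1(C)CC[C@@H](Br)C1(C)C | intermediate
13 | lithium enolate of 12 (not isolated) | C=C(O[Li])[C@]1(C)CC[C@@H](Br)C1(C)C | intermediate
14 | tert-butyl (4E)-8-[(1R,3R)-3-bromo-1,2,2-trimethylcyclopentyl]-5-methyl-8-oxooct-4-enoate | CC(C)(C)OC(=O)CC/C=C(\C)CCC(=O)[C@]1(C)CC[C@@H](Br)C1(C)C | intermediate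
15 | tert-butyl (4E,8R)-8-[(1R,3R)-3-bromo-1,2,2-trimethylcyclopentyl]-8-hydroxy-5-methyloct-4-enoate | CC(C)(C)OC(=O)CC/C=C(\C)CC[C@@H](O)[C@]1(C)CC[C@@H](Br)C1(C)C | intermediate
16 | methanesulfonate of 15 | CC(C)(C)OC(=O)CC/C=C(\C)CC[C@@H](OS(C)(=O)=O)[C@]1(C)CC[C@@H](Br)C1(C)C | intermediate
17 | ring-enlarged cyclohexyl cation, charge at C10 (not isolated) | CC(C)(C)OC(=O)CC/C=C(\C)CC[C@H]1[C+](C)CC[C@@H](Br)C1(C)C | intermediate
18 | trans-decalyl cation, charge at C8 (not isolated) | CC(C)(C)OC(=O)CC[C@H]1[C@]2(C)CC[C@@H](Br)C(C)(C)[C@H]2CC[C+]1C | intermediate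
19 | tert-butoxy lactonium ion (not isolated) | CC(C)(C)OC=1CC[C@H]2[C@]3(C)CC[C@@H](Br)C(C)(C)[C@H]3CC[C@]2(C)[O+]=1 | intermediate
20 | (3R,5S,8S,9S,10R)-3-bromo-14,15,16-trinorlabdan-13,8-olide | O=C1CC[C@H]2[C@]3(C)CC[C@@H](Br)C(C)(C)[C@H]3CC[C@]2(C)O1 | intermediate
21 | lithium alkoxide of the methyl hemiketal of 20 (not isolated) | [Li]OC1(C)CC[C@H]2[C@]3(C)CC[C@@H](Br)C(C)(C)[C@H]3CC[C@]2(C)O1 | intermediate
22 | (3R,5S,8S,9S,10R)-3-bromo-8-hydroxy-14,15-dinorlabdan-13-one | CC(=O)CC[C@H]1[C@]2(C)CC[C@@H](Br)C(C)(C)[C@H]2CC[C@]1(C)O | intermediate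
23 | ethyl (3R,5S,8S,9S,10R,13E)-3-bromo-8-hydroxylabd-13-en-15-oate | C/C(=C\C(=O)OCC)CC[C@H]1[C@]2(C)CC[C@@H](Br)C(C)(C)[C@H]2CC[C@]1(C)O | intermediate
24 | (3R,5S,8S,9S,10R,13E)-3-bromolabd-13-ene-8,15-diol | C/C(=C\CO)CC[C@H]1[C@]2(C)CC[C@@H](Br)C(C)(C)[C@H]2CC[C@]1(C)O | target

**Step count**

Total step count: 13. Longest linear sequence: 10 steps (steps 4 to 13, from 7).

**Steps most likely to fail**

1. Step 10.
   - What may go wrong: proton loss from the ring-enlarged cation before ring B closes (an interrupted cascade). A competing shift of C1 or C20 is judged the lesser risk.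
   - Fallback (known chemistry), from 16 back to 20: the cascade is split into two separate, known operations.
   - Acetolysis of 16 (AcOH, NaOAc, 60 °C) is the classical Wagner–Meerwein ring expansion with proton loss. It should give the ring-enlarged olefin tert-butyl (4E)-7-[(5R)-5-bromo-2,6,6-trimethylcyclohex-1-en-1-yl]-5-methylhept-4-enoate F1.
   - ClSO3H in 2-nitropropane at −78 °C, the known superacid closure of monocyclic homofarnesic-type acids to lactones, then protonates C5, closes rings B and C and cleaves the tert-butyl group.
   - The preference of the C3 bromine for the equatorial position of the chair should choose the face of protonation, and the route is rejoined at 20.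

2. Step 6.
   - What may go wrong: ionisation of the activated neopentylic carbinol with methyl shift, or elimination toward C2, instead of SN2.
   - Fallback, from 9 back to 12, bypassing 11: the electrophile is changed from an activated alcohol to the strained bridged lactone itself.
   - Bromotrimethylsilane (CHCl3, 60 °C) should open 9 by alkyl–oxygen cleavage with inversion at C3, driven by release of the bicyclic strain. The product is trimethylsilyl (1R,3R)-3-bromo-1,2,2-trimethylcyclopentane-1-carboxylate F2.
   - Oxalyl chloride with catalytic DMF converts the silyl ester under neutral conditions into (1R,3R)-3-bromo-1,2,2-trimethylcyclopentane-1-carbonyl chloride F3.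
   - Me2CuLi (Et2O, −78 °C) then gives 12.

3. Step 8.
   - What may go wrong: sluggish reduction of the very hindered ketone, poor facial selectivity if the bias of the substrate opposes the catalyst, and hydroboration of the alkene on forcing.
   - Fallback, from 14 back to 15: catalyst control is given up for separation and recycling.
   - NaBH4 with CeCl3 in MeOH at 0 °C should give 15 together with its C5 epimer, tert-butyl (4E,8S)-8-[(1R,3R)-3-bromo-1,2,2-trimethylcyclopentyl]-8-hydroxy-5-methyloct-4-enoate F4.
   - The two diastereomers are separated on silica. F4 is oxidised back to 14 with Dess–Martin periodinane and reduced again, and 15 goes on to step 9.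

**Further compounds**

F1 | step 10 | tert-butyl (4E)-7-[(5R)-5-bromo-2,6,6-trimethylcyclohex-1-en-1-yl]-5-methylhept-4-enoate | CC(C)(C)OC(=O)CC/C=C(\C)CCC1=C(C)CC[C@@H](Br)C1(C)C
F2 | step 6 | trimethylsilyl (1R,3R)-3-bromo-1,2,2-trimethylcyclopentane-1-carboxylate | C[Si](C)(C)OC(=O)[C@]1(C)CC[C@@H](Br)C1(C)C
F3 | step 6 | (1R,3R)-3-bromo-1,2,2-trimethylcyclopentane-1-carbonyl chloride | ClC(=O)[C@]1(C)CC[C@@H](Br)C1(C)C
F4 | step 8 | tert-butyl (4E,8S)-8-[(1R,3R)-3-bromo-1,2,2-trimethylcyclopentyl]-8-hydroxy-5-methyloct-4-enoate | CC(C)(C)OC(=O)CC/C=C(\C)CC[C@H](O)[C@]1(C)CC[C@@H](Br)C1(C)C
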